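**Retrosynthetic overview**
- Feature: in ring B of the tetralin (C1–C2–C3–C4–C4a–C8a) the C3–C4 bond joins a benzylic CH2 (C4) to the CH(CH2OMe) carbon C3. An NH placed between these two atoms expands ring B to the seven-membered ring of a 2-benzazepine, where C4 is a benzylamine carbon and C3 is the α-carbon of a reduced α-amino acid.
- Last disconnection: C3–C4, formed by deleting that nitrogen (isodiazene, loss of N2, radical recombination). The benzazepine comes from its lactam, whose C4 carbon is CO inserted into an Ar–Br bond.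
- C2–C3 comes from an L-proline Mannich reaction of a 3,3-diarylpropanal with the glyoxylate imine, which sets C2 and pre-sets C3. C1 comes from a rhodium/diene conjugate arylation of the 2-bromo-enal.
- Ring order: both arenes are bought, the azepine ring is closed in step 8, and it is contracted to carbocyclic ring B in step 10.

Key step: step 10

Assumption: the (R,R) antipode of the diene ligand is taken to deliver the aryl group to the Re face of C-β of the bromo-enal, by analogy with its sense on acyclic (E)-enones. If a test run shows the opposite sense, the (S,S) ligand is used and nothing else changes.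

Atom map: tetralin C4/C3/C2/C1 correspond to benzazepine C1/C3/C4/C5. The target is 1,2-cis and 2,3-trans.

**Step 1**
Reactants: 1 2-bromo-4,5-dimethoxybenzaldehyde; 2 (triphenylphosphoranylidene)acetaldehyde
Product: 3 (E)-3-(2-bromo-4,5-dimethoxyphenyl)prop-2-enal
Conditions: 2 (1.1 equiv), toluene, 80 °C
Reagents that add atoms: none
Why: Wittig olefination, in which the stabilised formyl ylide gives the (E)-enal, the aryl bromide and the ethers are inert, and keeping the ylide near one equivalent limits a second homologation to the dienal.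

**Step 2**
Reactants: 3 (E)-3-(2-bromo-4,5-dimethoxyphenyl)prop-2-enal; 4 3,4-dimethoxyphenylboronic acid
Product: 5 (S)-3-(2-bromo-4,5-dimethoxyphenyl)-3-(3,4-dimethoxyphenyl)propanal
Conditions: [RhCl(C2H4)2]2 (1.5 mol %), (1R,4R)-2,5-diphenylbicyclo[2.2.2]octa-2,5-diene (3.3 mol %), 4 (1.5 equiv), KOH (0.3 equiv), MeOH/H2O 10:1, 50 °C
Reagents that add atoms: none
Why: Hayashi–Miyaura asymmetric 1,4-addition, in which a chiral diene on monovalent rhodium makes the aryl–rhodium species insert the C=C bond of the enal in preference to C=O and leave the Ar–Br bond alone, and the C2-symmetric ligand exposes the Re face of C-β, which sets the diarylmethine centre (C1 of the target) as (S).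

**Step 3**
Reactants: 6 ethyl glyoxylate; 7 4-methoxyaniline
Product: 8 ethyl (E)-2-[(4-methoxyphenyl)imino]acetate
Conditions: 6 (50% in toluene), MgSO4, CH2Cl2, rt; filtered, evaporated and used directly
Reagents that add atoms: none
Why: Imine condensation of the highly electrophilic glyoxylate aldehyde with an electron-rich aniline, driven by the drying agent, gives the (E)-imine.

**Step 4**
Reactants: 5 (S)-3-(2-bromo-4,5-dimethoxyphenyl)-3-(3,4-dimethoxyphenyl)propanal; 8 ethyl (E)-2-[(4-methoxyphenyl)imino]acetate
Product: 9 ethyl (2S,3S,4S)-4-(2-bromo-4,5-dimethoxyphenyl)-4-(3,4-dimethoxyphenyl)-3-formyl-2-[(4-methoxyphenyl)amino]butanoate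
Conditions: L-proline (20 mol %), 8 (1.3 equiv), dioxane, rt; aqueous work-up, crude product taken on at once
Reagents that add atoms: none
Why: Proline-catalysed direct asymmetric Mannich reaction, in which the (E)-enamine of 5 adds through the hydrogen-bonded chair-like transition state to the Si face of the activated (E)-imine, so that L-proline fixes both new centres as (2S,3S)-syn under catalyst control, as is known for β-branched aldehydes, while the (4S) centre is untouched.

**Step 5**
Reactants: 9 ethyl (2S,3S,4S)-4-(2-bromo-4,5-dimethoxyphenyl)-4-(3,4-dimethoxyphenyl)-3-formyl-2-[(4-methoxyphenyl)amino]butanoate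
Product: 10 (2S,3S)-2-[(S)-(2-bromo-4,5-dimethoxyphenyl)(3,4-dimethoxyphenyl)methyl]-3-[(4-methoxyphenyl)amino]butane-1,4-diol
Conditions: LiBH4 (3 equiv), THF, 0 °C to rt
Reagents that add atoms: none
Why: Borohydride reduction of the aldehyde and the activated α-amino ester in one operation removes the acidic formyl α-proton before that centre can epimerise, and LiBH4 does not reduce the aryl bromide.

**Step 6**
Reactants: 10 (2S,3S)-2-[(S)-(2-bromo-4,5-dimethoxyphenyl)(3,4-dimethoxyphenyl)methyl]-3-[(4-methoxyphenyl)amino]butane-1,4-diol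
Product: 11 N-[(2S,3S,4S)-4-(2-bromo-4,5-dimethoxyphenyl)-4-(3,4-dimethoxyphenyl)-1-methoxy-3-(methoxymethyl)butan-2-yl]-4-methoxyaniline
Conditions: NaH (2.3 equiv), THF, 0 °C; then MeI (2.3 equiv), 0 °C to rt
Reagents that add atoms: iodomethane, CI
Why: Williamson ether synthesis on the preformed disodium dialkoxide, a selectivity known from the O-methylation of unprotected amino alcohols, because the alkoxides react with MeI far faster than the neutral, α-branched N-aryl amine as long as base and MeI stay close to two equivalents.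

**Step 7**
Reactants: 11 N-[(2S,3S,4S)-4-(2-bromo-4,5-dimethoxyphenyl)-4-(3,4-dimethoxyphenyl)-1-methoxy-3-(methoxymethyl)butan-2-yl]-4-methoxyaniline
Product: 12 (2S,3S,4S)-4-(2-bromo-4,5-dimethoxyphenyl)-4-(3,4-dimethoxyphenyl)-1-methoxy-3-(methoxymethyl)butan-2-amine
Conditions: H5IO6 (1.0 equiv), 1 M aq. H2SO4, MeCN/H2O 1:1, rt; acidic phase washed with CH2Cl2, then basified and extracted
Reagents that add atoms: none
Why: Oxidative N-dearylation of a p-methoxyphenyl amine, in which the p-anisidine ring is oxidised at a much lower potential than the two veratryl rings, one equivalent of periodic acid takes it to the quinone iminium ion that water cleaves to the protonated primary amine, and the methyl ethers leave no vicinal amino alcohol for periodate to cleave.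

**Step 8**
Reactants: 12 (2S,3S,4S)-4-(2-bromo-4,5-dimethoxyphenyl)-4-(3,4-dimethoxyphenyl)-1-methoxy-3-(methoxymethyl)butan-2-amine
Product: 13 (3S,4S,5S)-5-(3,4-dimethoxyphenyl)-7,8-dimethoxy-3,4-bis(methoxymethyl)-2,3,4,5-tetrahydro-1H-2-benzazepin-1-one
Conditions: Pd(OAc)2 (5 mol %), Xantphos (6 mol %), CO (1 atm), Et3N (3 equiv), toluene (0.02 M), 100 °C
Reagents that add atoms: carbon monoxide, [C-]#[O+]
Why: Palladium-catalysed intramolecular aminocarbonylation of an aryl bromide, a known entry to 2-benzazepin-1-ones, in which oxidative addition to zerovalent palladium, CO insertion and capture of the acyl-palladium species by the tethered primary amine close the seven-membered lactam, and with CO present and only Et3N as base the carbonylation outruns Buchwald–Hartwig closure to the tetrahydroquinoline.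

**Step 9**
Reactants: 13 (3S,4S,5S)-5-(3,4-dimethoxyphenyl)-7,8-dimethoxy-3,4-bis(methoxymethyl)-2,3,4,5-tetrahydro-1H-2-benzazepin-1-one
Product: 14 (3S,4S,5S)-5-(3,4-dimethoxyphenyl)-7,8-dimethoxy-3,4-bis(methoxymethyl)-2,3,4,5-tetrahydro-1H-2-benzazepine (4,5-cis, 3,4-trans)
Conditions: LiAlH4 (3 equiv), THF, reflux; aqueous NaOH work-up
Reagents that add atoms: none
Why: Standard LiAlH4 reduction of a secondary benzolactam to the cyclic benzylic amine, with no stereocentre α to the carbonyl group and with inert methyl ethers.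

**Step 10**
Reactants: 14 (3S,4S,5S)-5-(3,4-dimethoxyphenyl)-7,8-dimethoxy-3,4-bis(methoxymethyl)-2,3,4,5-tetrahydro-1H-2-benzazepine; 15 N-(benzyloxy)-N-(pivaloyloxy)-4-(trifluoromethyl)benzamide
Product: 19 (1S,2S,3S)-1-(3,4-dimethoxyphenyl)-6,7-dimethoxy-2,3-bis(methoxymethyl)-1,2,3,4-tetrahydronaphthalene (target), via alkoxyhydrazide 16 (not isolated), via isodiazene 17 (not isolated), via diradical 18 (not isolated)
Conditions: 15 (1.5 equiv), degassed THF (0.05 M), 45 °C; chromatography removes any C3 epimer
Reagents that add atoms: none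
Why: Nitrogen deletion with an anomeric amide starts when the N–H of 14, its only nucleophile, displaces pivalate at the amide nitrogen of 15 to give 16, whose benzyloxy group migrates to the acyl carbon (HERON-type rearrangement) and releases an ester and isodiazene 17. 17 loses N2, the weaker benzylic C1–N bond breaking first, and leaves the singlet 1,6-diradical 18 (ArCH2 radical at tetralin C4 and secondary alkyl radical at C3). The closest known reactions are the ring contractions of cyclic α-aryl and benzo-fused secondary amines with this reagent, in which one benzylic and one unstabilised carbon are likewise joined. Ring B closes by intramolecular radical–radical recombination of 18, which contracts the seven-membered ring to the six-membered ring and forms C3–C4. C1 and C2 are not touched, and at C3 two effects point the same way: 14 already holds the C3 branch trans to the C2 branch, so fast collapse of the singlet pair gives retention, and if the planar radical rotates first the half-chair closure should still place CH2OMe equatorial, because the other face would set it 1,3-diaxial to the pseudoaxial C1 aryl group, a substrate bias that is expected but remains to be shown. The step needs recombination to outrun disproportionation (hydrogen transfer from C2–H or from the C3 side chain to the benzylic radical), and the short tether, the singlet spin state and the absence of oxygen favour it.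

**Compound list**
1 | 2-bromo-4,5-dimethoxybenzaldehyde | COc1cc(Br)c(C=O)cc1OC | starting material
2 | (triphenylphosphoranylidene)acetaldehyde | O=CC=P(c1ccccc1)(c1ccccc1)c1ccccc1 | starting material
3 | (E)-3-(2-bromo-4,5-dimethoxyphenyl)prop-2-enal | COc1cc(Br)c(/C=C/C=O)cc1OC | intermediate
4 | 3,4-dimethoxyphenylboronic acid | COc1ccc(B(O)O)cc1OC | starting material
5 | (S)-3-(2-bromo-4,5-dimethoxyphenyl)-3-(3,4-dimethoxyphenyl)propanal | O=CC[C@@H](c1ccc(OC)c(OC)c1)c1cc(OC)c(OC)cc1Br | intermediate
6 | ethyl glyoxylate | CCOC(=O)C=O | starting material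
7 | 4-methoxyaniline | COc1ccc(N)cc1 | starting material
8 | ethyl (E)-2-[(4-methoxyphenyl)imino]acetate | CCOC(=O)/C=N/c1ccc(OC)cc1 | intermediate
9 | ethyl (2S,3S,4S)-4-(2-bromo-4,5-dimethoxyphenyl)-4-(3,4-dimethoxyphenyl)-3-formyl-2-[(4-methoxyphenyl)amino]butanoate | CCOC(=O)[C@@H](Nc1ccc(OC)cc1)[C@@H](C=O)[C@@H](c1ccc(OC)c(OC)c1)c1cc(OC)c(OC)cc1Br | intermediate
10 | (2S,3S)-2-[(S)-(2-bromo-4,5-dimethoxyphenyl)(3,4-dimethoxyphenyl)methyl]-3-[(4-methoxyphenyl)amino]butane-1,4-diol | OC[C@@H](Nc1ccc(OC)cc1)[C@@H](CO)[C@@H](c1ccc(OC)c(OC)c1)c1cc(OC)c(OC)cc1Br | intermediate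
11 | N-[(2S,3S,4S)-4-(2-bromo-4,5-dimethoxyphenyl)-4-(3,4-dimethoxyphenyl)-1-methoxy-3-(methoxymethyl)butan-2-yl]-4-methoxyaniline | COC[C@@H](Nc1ccc(OC)cc1)[C@@H](COC)[C@@H](c1ccc(OC)c(OC)c1)c1cc(OC)c(OC)cc1Br | intermediate
12 | (2S,3S,4S)-4-(2-bromo-4,5-dimethoxyphenyl)-4-(3,4-dimethoxyphenyl)-1-methoxy-3-(methoxymethyl)butan-2-amine | COC[C@@H](N)[C@@H](COC)[C@@H](c1ccc(OC)c(OC)c1)c1cc(OC)c(OC)cc1Br | intermediate
13 | (3S,4S,5S)-5-(3,4-dimethoxyphenyl)-7,8-dimethoxy-3,4-bis(methoxymethyl)-2,3,4,5-tetrahydro-1H-2-benzazepin-1-one | COC[C@H]1NC(=O)c2cc(OC)c(OC)cc2[C@H](c2ccc(OC)c(OC)c2)[C@@H]1COC | intermediate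
14 | (3S,4S,5S)-5-(3,4-dimethoxyphenyl)-7,8-dimethoxy-3,4-bis(methoxymethyl)-2,3,4,5-tetrahydro-1H-2-benzazepine | COC[C@H]1NCc2cc(OC)c(OC)cc2[C@H](c2ccc(OC)c(OC)c2)[C@@H]1COC | intermediate
15 | N-(benzyloxy)-N-(pivaloyloxy)-4-(trifluoromethyl)benzamide | CC(C)(C)C(=O)ON(OCc1ccccc1)C(=O)c1ccc(C(F)(F)F)cc1 | starting material
16 | N-(benzyloxy)-N-[(3S,4S,5S)-5-(3,4-dimethoxyphenyl)-7,8-dimethoxy-3,4-bis(methoxymethyl)-1,3,4,5-tetrahydro-2H-2-benzazepin-2-yl]-4-(trifluoromethyl)benzamide | COC[C@H]1N(N(OCc3ccccc3)C(=O)c3ccc(C(F)(F)F)cc3)Cc2cc(OC)c(OC)cc2[C@H](c2ccc(OC)c(OC)c2)[C@@H]1COC | intermediate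
17 | isodiazene (1,1-diazene) of 14, ring N+=N− | COC[C@H]1[N+](=[N-])Cc2cc(OC)c(OC)cc2[C@H](c2ccc(OC)c(OC)c2)[C@@H]1COC | intermediate
18 | singlet 1,6-diradical, benzylic CH2 radical and secondary CH radical, with the C1 and C2 centres of the target intact | COC[CH][C@@H](COC)[C@@H](c1ccc(OC)c(OC)c1)c1cc(OC)c(OC)cc1[CH2] | intermediate
19 | (1S,2S,3S)-1-(3,4-dimethoxyphenyl)-6,7-dimethoxy-2,3-bis(methoxymethyl)-1,2,3,4-tetrahydronaphthalene | COC[C@H]1Cc2cc(OC)c(OC)cc2[C@H](c2ccc(OC)c(OC)c2)[C@@H]1COC | target

**Step count**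
Total step count: 10. Longest linear sequence: 9 (steps 1, 2 and 4–10, starting from 1). Step 3 is a one-step side branch.

**Steps most likely to fail**

**Step 10.**
- What may go wrong:
  - Substitution at the anomeric-amide nitrogen by the α-branched amine may be slow.
  - The liberated carboxylic acid may tie up the amine.
  - Hydrogen transfer within the radical pair may compete with recombination.
  - The planar C3 radical may rotate before collapse and erode the configuration.
- The fallback sets out from 14 and comes back at isodiazene 17.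
- 14 is treated with 1-(azidosulfonyl)-2,3-dimethylimidazolium triflate (MeCN, 0 °C to rt) to give the isolable benzazepine-2-sulfonyl azide F1.
- Heating F1 in chlorobenzene at about 120 °C starts a Curtius-type shift of the amino group from sulfur to nitrogen. The N-sulfonylamine formed this way sheds SO2 to give 17, which goes on to 18 and 19 as before.
- N–N bond formation becomes an unhindered sulfonyl transfer followed by a unimolecular rearrangement in an acid-free medium. The radical pair is also generated in a second solvent and temperature regime.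
- This fallback addresses the N–N bond-forming stage. It does not change the intrinsic partition of 18.

**Step 4.**
- What may go wrong:
  - Enamine formation from the β,β-diaryl aldehyde may be slow.
  - L-proline and the existing (S) centre may be a mismatched pair.
  - The formyl-bearing carbon may epimerise before reduction.
- The fallback sets out from 5 and comes back at 12, so it also replaces steps 5–7. It exchanges enamine catalysis for a stoichiometric metal enolate and a sulfinyl auxiliary that is removed with acid.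
- Pinnick oxidation (NaClO2, NaH2PO4, 2-methyl-2-butene, t-BuOH/H2O) gives the diarylpropanoic acid F2. Fischer esterification (MeOH, cat. H2SO4) then gives the methyl ester F3.
- Methoxyacetaldehyde and (R)-tert-butanesulfinamide (CuSO4, CH2Cl2) give the sulfinyl imine F4.
- The titanium enolate of F3 (LiN(iPr)2, THF, −78 °C; then ClTi(OiPr)3) adds to F4 through a closed Zimmerman–Traxler chair. This is the known route to syn α-substituted β-amino esters, and with the (R)-sulfinyl group it is expected to give the (2S,3S) adduct F5.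
- LiBH4 reduces the ester to the sulfinamido alcohol F6. HCl in MeOH then frees the amino alcohol F7.
- Alkoxide formation with KH followed by one equivalent of MeI gives 12.

**Step 8.**
- What may go wrong:
  - Oxidative addition to the electron-rich, ortho-hindered Ar–Br bond may be sluggish.
  - The primary amine may bind the catalyst.
  - Direct C–N coupling may close the six-membered ring instead.
  - Intermolecular amide formation may compete with ring closure.
- The fallback sets out from 12 and comes back at 14, so it also replaces step 9. It installs the benzylic carbon by polar chemistry.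
- Boc2O (Et3N, CH2Cl2) gives the carbamate F8.
- n-BuLi (2.2 equiv, THF, −78 °C) deprotonates N–H and then effects bromine–lithium exchange. A DMF quench gives the benzaldehyde F9.
- CF3CO2H in CH2Cl2 removes the Boc group. On neutralisation the amino aldehyde condenses to the cyclic imine F10, which NaBH4 in MeOH reduces to 14 (intramolecular reductive amination).

**Further compounds**
F1 | step 10 | (3S,4S,5S)-5-(3,4-dimethoxyphenyl)-7,8-dimethoxy-3,4-bis(methoxymethyl)-1,3,4,5-tetrahydro-2H-2-benzazepine-2-sulfonyl azide | COC[C@H]1N(S(=O)(=O)N=[N+]=[N-])Cc2cc(OC)c(OC)cc2[C@H](c2ccc(OC)c(OC)c2)[C@@H]1COC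
F2 | step 4 | (S)-3-(2-bromo-4,5-dimethoxyphenyl)-3-(3,4-dimethoxyphenyl)propanoic acid | OC(=O)C[C@@H](c1ccc(OC)c(OC)c1)c1cc(OC)c(OC)cc1Br
F3 | step 4 | methyl (S)-3-(2-bromo-4,5-dimethoxyphenyl)-3-(3,4-dimethoxyphenyl)propanoate | COC(=O)C[C@@H](c1ccc(OC)c(OC)c1)c1cc(OC)c(OC)cc1Br
F4 | step 4 | (R,E)-N-(2-methoxyethylidene)-2-methylpropane-2-sulfinamide | CC(C)(C)[S@@](=O)/N=C/COC
F5 | step 4 | methyl (2S,3S)-2-[(S)-(2-bromo-4,5-dimethoxyphenyl)(3,4-dimethoxyphenyl)methyl]-3-{[(R)-tert-butylsulfinyl]amino}-4-methoxybutanoate | COC[C@@H](N[S@](=O)C(C)(C)C)[C@@H](C(=O)OC)[C@@H](c1ccc(OC)c(OC)c1)c1cc(OC)c(OC)cc1Br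
F6 | step 4 | (R)-N-{(2S,3S)-3-[(S)-(2-bromo-4,5-dimethoxyphenyl)(3,4-dimethoxyphenyl)methyl]-4-hydroxy-1-methoxybutan-2-yl}-2-methylpropane-2-sulfinamide | COC[C@@H](N[S@](=O)C(C)(C)C)[C@@H](CO)[C@@H](c1ccc(OC)c(OC)c1)c1cc(OC)c(OC)cc1Br
F7 | step 4 | (2S,3S)-3-amino-2-[(S)-(2-bromo-4,5-dimethoxyphenyl)(3,4-dimethoxyphenyl)methyl]-4-methoxybutan-1-ol | COC[C@@H](N)[C@@H](CO)[C@@H](c1ccc(OC)c(OC)c1)c1cc(OC)c(OC)cc1Br
F8 | step 8 | tert-butyl N-[(2S,3S,4S)-4-(2-bromo-4,5-dimethoxyphenyl)-4-(3,4-dimethoxyphenyl)-1-methoxy-3-(methoxymethyl)butan-2-yl]carbamate | COC[C@@H](NC(=O)OC(C)(C)C)[C@@H](COC)[C@@H](c1ccc(OC)c(OC)c1)c1cc(OC)c(OC)cc1Br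
F9 | step 8 | tert-butyl N-[(2S,3S,4S)-4-(3,4-dimethoxyphenyl)-4-(2-formyl-4,5-dimethoxyphenyl)-1-methoxy-3-(methoxymethyl)butan-2-yl]carbamate | COC[C@@H](NC(=O)OC(C)(C)C)[C@@H](COC)[C@@H](c1ccc(OC)c(OC)c1)c1cc(OC)c(OC)cc1C=O
F10 | step 8 | (3S,4S,5S)-5-(3,4-dimethoxyphenyl)-7,8-dimethoxy-3,4-bis(methoxymethyl)-4,5-dihydro-3H-2-benzazepine | COC[C@H]1N=Cc2cc(OC)c(OC)cc2[C@H](c2ccc(OC)c(OC)c2)[C@@H]1COC
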